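**Retrosynthetic overview** (germacrane locants: C1–C10 ring, C11–C13 lactone carbons, C14 = CH2O-tiglate, C15 = methyl)
1. The target is cut at C6–C7. Acyclic epoxy aldehyde 22 already holds the butenolide and the oxirane; an intramolecular Cr(II) (Nozaki–Hiyama/Barbier) allylation closes the ten-membered carbocycle last and gives the target directly.
2. Enabling feature: the array C6(OH)–C7–C11(=C13H2)–C12(=O)–O–C8 of the α-methylene γ-lactone ring is the retron of γ-attack (at C7) of a 3-(metallomethyl)but-2-en-4-olide on a C6 aldehyde. The cis-4,5-oxirane next to C6 and the C1=C10 olefin act as turn elements.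
3. 22 comes from allylic alcohol 20 (Sharpless epoxidation, oxidation). The butenolide comes from RCM of the 2-(bromomethyl)acrylate of vinyl carbinol 16, whose C8 centre is set by a first Sharpless epoxidation and zinc-mediated reductive opening.
4. The C1=C10 olefin with its 14-oxygen comes from hydroxyl-directed anti-allylmagnesiation/iodination of propargyl alcohol and B-alkyl Suzuki coupling with the C2–C6 diene 3.
5. Ring order: butenolide (step 11), oxirane (step 13), cyclodecene (step 15).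

Key step: step 15

Remark on the chemistry: the SMILES is read as (4S,5R,6S,7S,8S), with a cis-fused 4,5-oxirane (C3 and C6 on the same side), C2 and C9 trans across C1=C10 (CH2O-tiglate cis to C2), and the ester as tiglate ((E)-2-methylbut-2-enoate).

**Step 1**
Reactants: 1 (Z)-3-methylpent-2-en-4-yn-1-ol
Product: 2 (Z)-tert-butyldimethyl[(3-methylpent-2-en-4-yn-1-yl)oxy]silane
Conditions: TBSCl, imidazole, DMF, 0 °C to rt
Reagents that add atoms: tert-butyldimethylsilyl chloride, CC(C)(C)[Si](C)(C)Cl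
Why: Imidazole-promoted silylation of the primary alcohol masks the future C6 hydroxyl for the borane, acylation and metathesis steps; no stereocentre is involved.

**Step 2**
Reactants: 2 (Z)-tert-butyldimethyl[(3-methylpent-2-en-4-yn-1-yl)oxy]silane
Product: 3 (Z)-tert-butyldimethyl[(3-methylpenta-2,4-dien-1-yl)oxy]silane
Conditions: H2 (1 atm), Lindlar catalyst, quinoline, hexane, rt
Reagents that add atoms: none
Why: Lindlar semihydrogenation should stop at the vinyl group under quinoline poisoning and leaves the Z trisubstituted alkene (later C4=C5) untouched.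

**Step 3**
Reactants: 4 prop-2-yn-1-ol; 5 allylmagnesium bromide
Product: 7 (Z)-2-(iodomethylidene)pent-4-en-1-ol, via alkenylmagnesium alkoxide chelate 6 (not isolated)
Conditions: 5 (3 equiv), CuI (10 mol %), Et2O, −10 °C to rt; then I2, THF, −30 to 0 °C
Reagents that add atoms: iodine, II
Why: Hydroxyl-directed anti-carbomagnesiation of the propargylic alkoxide puts allyl on the internal carbon and magnesium on the terminal carbon, held cis to CH2O in a five-membered chelate; iodinolysis with retention should give the Z vinyl iodide, which fixes the C1=C10 geometry (C14 cis to iodine, allyl carbon C9 trans).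

**Step 4**
Reactants: 3 (Z)-tert-butyldimethyl[(3-methylpenta-2,4-dien-1-yl)oxy]silane; 7 (Z)-2-(iodomethylidene)pent-4-en-1-ol
Product: 9 (2Z,6Z)-2-allyl-8-[(tert-butyldimethylsilyl)oxy]-6-methylocta-2,6-dien-1-ol, via B-alkyl-9-BBN borane 8 (not isolated)
Conditions: 3, 9-BBN (1.0 equiv), THF, 0 °C to rt; then 7, PdCl2(dppf) (5 mol %), AsPh3, aq. Cs2CO3, DMF, rt
Reagents that add atoms: none
Why: 9-BBN hydroborates only the monosubstituted alkene of the diene (anti-Markovnikov), and the B-alkyl Suzuki–Miyaura coupling proceeds with retention at the vinyl iodide, so C2 ends cis to C14 and trans to C9; the free hydroxyl and the allyl group are tolerated when no excess borane is present.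

**Step 5**
Reactants: 9 (2Z,6Z)-2-allyl-8-[(tert-butyldimethylsilyl)oxy]-6-methylocta-2,6-dien-1-ol; 10 tigloyl chloride
Product: 11 (2Z,6Z)-2-allyl-8-[(tert-butyldimethylsilyl)oxy]-6-methylocta-2,6-dien-1-yl (E)-2-methylbut-2-enoate
Conditions: 10, Et3N, DMAP (cat.), CH2Cl2, 0 °C
Reagents that add atoms: none
Why: Acylation of the only free (primary allylic) hydroxyl installs the tiglate early; it is the thermodynamically preferred enoate geometry and is inert to all later steps.

**Step 6**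
Reactants: 11 (2Z,6Z)-2-allyl-8-[(tert-butyldimethylsilyl)oxy]-6-methylocta-2,6-dien-1-yl (E)-2-methylbut-2-enoate; 12 (Z)-but-2-ene-1,4-diol
Product: 13 (2Z,6Z)-8-[(tert-butyldimethylsilyl)oxy]-2-[(E)-4-hydroxybut-2-en-1-yl]-6-methylocta-2,6-dien-1-yl (E)-2-methylbut-2-enoate
Conditions: 12 (5 equiv), Hoveyda–Grubbs II (5 mol %), CH2Cl2, 40 °C
Reagents that add atoms: none
Why: Olefin cross-metathesis engages only the terminal alkene (the trisubstituted alkenes and the enoate are inert) and should give the E allylic alcohol under thermodynamic control.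

**Step 7**
Reactants: 13 (2Z,6Z)-8-[(tert-butyldimethylsilyl)oxy]-2-[(E)-4-hydroxybut-2-en-1-yl]-6-methylocta-2,6-dien-1-yl (E)-2-methylbut-2-enoate
Product: 14 (2Z,6Z)-8-[(tert-butyldimethylsilyl)oxy]-2-{[(2S,3S)-3-(hydroxymethyl)oxiran-2-yl]methyl}-6-methylocta-2,6-dien-1-yl (E)-2-methylbut-2-enoate
Conditions: Ti(OiPr)4, L-(+)-diethyl tartrate, t-BuOOH, 4 Å MS, CH2Cl2, −20 °C
Reagents that add atoms: tert-butyl hydroperoxide, CC(C)(C)OO
Why: Sharpless asymmetric epoxidation acts only on the free allylic alcohol; L-(+)-tartrate delivers oxygen to the face that gives the (2S,3S)-epoxide, which sets C8 as S by reagent control.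

**Step 8**
Reactants: 14 (2Z,6Z)-8-[(tert-butyldimethylsilyl)oxy]-2-{[(2S,3S)-3-(hydroxymethyl)oxiran-2-yl]methyl}-6-methylocta-2,6-dien-1-yl (E)-2-methylbut-2-enoate
Product: 15 (2Z,6Z)-8-[(tert-butyldimethylsilyl)oxy]-2-{[(2S,3R)-3-(iodomethyl)oxiran-2-yl]methyl}-6-methylocta-2,6-dien-1-yl (E)-2-methylbut-2-enoate
Conditions: I2, PPh3, imidazole, THF/MeCN, 0 °C
Reagents that add atoms: iodine, II
Why: Garegg–Samuelsson (Appel-type) iodination converts the primary alcohol under buffered conditions that leave the oxirane intact (the descriptor change at C7 is a priority effect only).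

**Step 9**
Reactants: 15 (2Z,6Z)-8-[(tert-butyldimethylsilyl)oxy]-2-{[(2S,3R)-3-(iodomethyl)oxiran-2-yl]methyl}-6-methylocta-2,6-dien-1-yl (E)-2-methylbut-2-enoate
Product: 16 (2Z,6Z)-8-[(tert-butyldimethylsilyl)oxy]-2-[(S)-2-hydroxybut-3-en-1-yl]-6-methylocta-2,6-dien-1-yl (E)-2-methylbut-2-enoate
Conditions: Zn dust, EtOH, 60 °C; aq. NH4Cl work-up
Reagents that add atoms: none
Why: Zinc insertion into the C–I bond and β-elimination of the oxirane oxygen (reductive epoxide opening) unveils the terminal vinyl group and leaves the C8–O bond untouched, so C8 stays S.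

**Step 10**
Reactants: 16 (2Z,6Z)-8-[(tert-butyldimethylsilyl)oxy]-2-[(S)-2-hydroxybut-3-en-1-yl]-6-methylocta-2,6-dien-1-yl (E)-2-methylbut-2-enoate; 17 2-(bromomethyl)acrylic acid
Product: 18 (2Z,6Z)-2-[(S)-2-{[2-(bromomethyl)acryloyl]oxy}but-3-en-1-yl]-8-[(tert-butyldimethylsilyl)oxy]-6-methylocta-2,6-dien-1-yl (E)-2-methylbut-2-enoate
Conditions: 17, DCC, DMAP (cat.), CH2Cl2, −10 to 0 °C
Reagents that add atoms: none
Why: Steglich esterification of the secondary allylic alcohol at low temperature and low DMAP loading should outrun N-alkylation by the allylic bromide; C8 is not touched.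

**Step 11**
Reactants: 18 (2Z,6Z)-2-[(S)-2-{[2-(bromomethyl)acryloyl]oxy}but-3-en-1-yl]-8-[(tert-butyldimethylsilyl)oxy]-6-methylocta-2,6-dien-1-yl (E)-2-methylbut-2-enoate
Product: 19 (2Z,6Z)-2-{[(S)-4-(bromomethyl)-5-oxo-2,5-dihydrofuran-2-yl]methyl}-8-[(tert-butyldimethylsilyl)oxy]-6-methylocta-2,6-dien-1-yl (E)-2-methylbut-2-enoate
Conditions: Grubbs II (10 mol %), CH2Cl2 (5 mM), 40 °C
Reagents that add atoms: none
Why: Ring-closing metathesis between the vinyl group and the 1,1-disubstituted acrylate forms the five-membered butenolide (C7=C11) with loss of ethene; the trisubstituted alkenes do not compete and the allylic bromide is tolerated by the ruthenium carbene.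

**Step 12**
Reactants: 19 (2Z,6Z)-2-{[(S)-4-(bromomethyl)-5-oxo-2,5-dihydrofuran-2-yl]methyl}-8-[(tert-butyldimethylsilyl)oxy]-6-methylocta-2,6-dien-1-yl (E)-2-methylbut-2-enoate
Product: 20 (2Z,6Z)-2-{[(S)-4-(bromomethyl)-5-oxo-2,5-dihydrofuran-2-yl]methyl}-8-hydroxy-6-methylocta-2,6-dien-1-yl (E)-2-methylbut-2-enoate
Conditions: aq. HF (48 %), MeCN, 0 °C
Reagents that add atoms: none
Why: Acidic fluoride desilylation of the primary allylic silyl ether is non-basic and non-nucleophilic toward the bromomethyl butenolide, the lactone and the tiglate.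

**Step 13**
Reactants: 20 (2Z,6Z)-2-{[(S)-4-(bromomethyl)-5-oxo-2,5-dihydrofuran-2-yl]methyl}-8-hydroxy-6-methylocta-2,6-dien-1-yl (E)-2-methylbut-2-enoate
Product: 21 (Z)-2-{[(S)-4-(bromomethyl)-5-oxo-2,5-dihydrofuran-2-yl]methyl}-5-[(2S,3R)-3-(hydroxymethyl)-2-methyloxiran-2-yl]pent-2-en-1-yl (E)-2-methylbut-2-enoate
Conditions: Ti(OiPr)4, D-(−)-diethyl tartrate, t-BuOOH, 4 Å MS, CH2Cl2, −20 °C
Reagents that add atoms: tert-butyl hydroperoxide, CC(C)(C)OO
Why: Sharpless asymmetric epoxidation of the Z trisubstituted (nerol-type) allylic alcohol with D-(−)-tartrate gives the cis-oxirane with C4 S and C5 R by reagent control; the remote C8 centre has no influence and the other alkenes lack a directing hydroxyl.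

**Step 14**
Reactants: 21 (Z)-2-{[(S)-4-(bromomethyl)-5-oxo-2,5-dihydrofuran-2-yl]methyl}-5-[(2S,3R)-3-(hydroxymethyl)-2-methyloxiran-2-yl]pent-2-en-1-yl (E)-2-methylbut-2-enoate
Product: 22 (Z)-2-{[(S)-4-(bromomethyl)-5-oxo-2,5-dihydrofuran-2-yl]methyl}-5-[(2S,3S)-3-formyl-2-methyloxiran-2-yl]pent-2-en-1-yl (E)-2-methylbut-2-enoate
Conditions: Dess–Martin periodinane, NaHCO3, CH2Cl2, 0 °C to rt
Reagents that add atoms: none
Why: Buffered Dess–Martin oxidation gives the α,β-epoxy aldehyde without epimerisation at C5 (the descriptor change is a priority effect) and without touching the bromide.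

**Step 15**
Reactants: 22 (Z)-2-{[(S)-4-(bromomethyl)-5-oxo-2,5-dihydrofuran-2-yl]methyl}-5-[(2S,3S)-3-formyl-2-methyloxiran-2-yl]pent-2-en-1-yl (E)-2-methylbut-2-enoate
Product: 24 CNP0116446.1 (target), via allylchromium(III) dichloride 23 (not isolated)
Conditions: CrCl2 (10 equiv), THF, rt, slow addition of 22 (final 1 mM); aq. NH4Cl work-up
Reagents that add atoms: none
Why: Cr(II) inserts selectively into the allylic C–Br bond to give allylchromium(III) 23, which adds through its γ-carbon (C7) to the C6 aldehyde in a closed chair (Zimmerman–Traxler) transition state and shifts the double bond to C11=C13; the closest known reaction type is the Nozaki–Hiyama (Cr-Barbier) allylation of aldehydes by 3-(bromomethyl)butenolides, combined with macrocyclic Barbier allylations of α,β-epoxy aldehydes to cyclodecenes. The ten-membered carbocycle is closed by C6–C7 bond formation in 10-exo-trig mode at the carbonyl (SE2′ at the allylmetal), with the cis-oxirane (C3 and C6 on one face) and the trisubstituted C1=C10 olefin as turn elements that hold C6 near C7. C7 is set by attack on the butenolide face anti to the C8–C9 bond, which gives the trans-fused lactone (7S) and is the only mode that lets both new ring bonds sit pseudo-equatorially on the lactone. C6 is set by the chair: the ring-locked E relationship of C8 to CH2Cr and an equatorial C5 give the 6,7-anti product (6S). The same sense results from attack on the C5–H side of a chromium-bridged (aldehyde O/oxirane O) conformer, and the intrinsic Felkin bias of α,β-epoxy aldehydes that opposes it is weak, so control by the allyl partner should prevail. The step needs chemoselective insertion (only the allylic bromide reacts with CrCl2; tiglate, lactone, oxirane and aldehyde are inert), γ-regioselectivity (enforced by the six-membered transition state) and suppression of oligomerisation (slow addition to 1 mM).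

**Compound list**
1 | (Z)-3-methylpent-2-en-4-yn-1-ol | C#C/C(C)=C\CO | starting material
2 | (Z)-tert-butyldimethyl[(3-methylpent-2-en-4-yn-1-yl)oxy]silane | C#C/C(C)=C\CO[Si](C)(C)C(C)(C)C | intermediate
3 | (Z)-tert-butyldimethyl[(3-methylpenta-2,4-dien-1-yl)oxy]silane | C=C/C(C)=C\CO[Si](C)(C)C(C)(C)C | intermediate
4 | prop-2-yn-1-ol | C#CCO | starting material
5 | allylmagnesium bromide | C=CC[Mg]Br | starting material
6 | alkenylmagnesium alkoxide chelate (4-allyl-2,5-dihydro-1,2-oxamagnesole) | C=CCC1=C[Mg]OC1 | intermediate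
7 | (Z)-2-(iodomethylidene)pent-4-en-1-ol | OC/C(CC=C)=C\I | intermediate
8 | 9-[(Z)-5-[(tert-butyldimethylsilyl)oxy]-3-methylpent-3-en-1-yl]-9-borabicyclo[3.3.1]nonane | B1(CC/C(C)=C\CO[Si](C)(C)C(C)(C)C)C2CCCC1CCC2 | intermediate
9 | (2Z,6Z)-2-allyl-8-[(tert-butyldimethylsilyl)oxy]-6-methylocta-2,6-dien-1-ol | OC/C(CC=C)=C\CC/C(C)=C\CO[Si](C)(C)C(C)(C)C | intermediate
10 | tigloyl chloride ((E)-2-methylbut-2-enoyl chloride) | C/C=C(\C)C(Cl)=O | starting material
11 | (2Z,6Z)-2-allyl-8-[(tert-butyldimethylsilyl)oxy]-6-methylocta-2,6-dien-1-yl (E)-2-methylbut-2-enoate | C/C=C(\C)C(=O)OC/C(CC=C)=C\CC/C(C)=C\CO[Si](C)(C)C(C)(C)C | intermediate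
12 | (Z)-but-2-ene-1,4-diol | OC/C=C\CO | starting material
13 | (2Z,6Z)-8-[(tert-butyldimethylsilyl)oxy]-2-[(E)-4-hydroxybut-2-en-1-yl]-6-methylocta-2,6-dien-1-yl (E)-2-methylbut-2-enoate | C/C=C(\C)C(=O)OC/C(C/C=C/CO)=C\CC/C(C)=C\CO[Si](C)(C)C(C)(C)C | intermediate
14 | (2Z,6Z)-8-[(tert-butyldimethylsilyl)oxy]-2-{[(2S,3S)-3-(hydroxymethyl)oxiran-2-yl]methyl}-6-methylocta-2,6-dien-1-yl (E)-2-methylbut-2-enoate | C/C=C(\C)C(=O)OC/C(C[C@@H]1O[C@H]1CO)=C\CC/C(C)=C\CO[Si](C)(C)C(C)(C)C | intermediate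
15 | (2Z,6Z)-8-[(tert-butyldimethylsilyl)oxy]-2-{[(2S,3R)-3-(iodomethyl)oxiran-2-yl]methyl}-6-methylocta-2,6-dien-1-yl (E)-2-methylbut-2-enoate | C/C=C(\C)C(=O)OC/C(C[C@@H]1O[C@H]1CI)=C\CC/C(C)=C\CO[Si](C)(C)C(C)(C)C | intermediate
16 | (2Z,6Z)-8-[(tert-butyldimethylsilyl)oxy]-2-[(S)-2-hydroxybut-3-en-1-yl]-6-methylocta-2,6-dien-1-yl (E)-2-methylbut-2-enoate | C/C=C(\C)C(=O)OC/C(C[C@H](O)C=C)=C\CC/C(C)=C\CO[Si](C)(C)C(C)(C)C | intermediate
17 | 2-(bromomethyl)acrylic acid | C=C(CBr)C(=O)O | starting material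
18 | (2Z,6Z)-2-[(S)-2-{[2-(bromomethyl)acryloyl]oxy}but-3-en-1-yl]-8-[(tert-butyldimethylsilyl)oxy]-6-methylocta-2,6-dien-1-yl (E)-2-methylbut-2-enoate | C/C=C(\C)C(=O)OC/C(C[C@H](OC(=O)C(=C)CBr)C=C)=C\CC/C(C)=C\CO[Si](C)(C)C(C)(C)C | intermediate
19 | (2Z,6Z)-2-{[(S)-4-(bromomethyl)-5-oxo-2,5-dihydrofuran-2-yl]methyl}-8-[(tert-butyldimethylsilyl)oxy]-6-methylocta-2,6-dien-1-yl (E)-2-methylbut-2-enoate | C/C=C(\C)C(=O)OC/C(C[C@@H]1OC(=O)C(CBr)=C1)=C\CC/C(C)=C\CO[Si](C)(C)C(C)(C)C | intermediate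
20 | (2Z,6Z)-2-{[(S)-4-(bromomethyl)-5-oxo-2,5-dihydrofuran-2-yl]methyl}-8-hydroxy-6-methylocta-2,6-dien-1-yl (E)-2-methylbut-2-enoate | C/C=C(\C)C(=O)OC/C(C[C@@H]1OC(=O)C(CBr)=C1)=C\CC/C(C)=C\CO | intermediate
21 | (Z)-2-{[(S)-4-(bromomethyl)-5-oxo-2,5-dihydrofuran-2-yl]methyl}-5-[(2S,3R)-3-(hydroxymethyl)-2-methyloxiran-2-yl]pent-2-en-1-yl (E)-2-methylbut-2-enoate | C/C=C(\C)C(=O)OC/C(C[C@@H]1OC(=O)C(CBr)=C1)=C\CC[C@]1(C)O[C@@H]1CO | intermediate
22 | (Z)-2-{[(S)-4-(bromomethyl)-5-oxo-2,5-dihydrofuran-2-yl]methyl}-5-[(2S,3S)-3-formyl-2-methyloxiran-2-yl]pent-2-en-1-yl (E)-2-methylbut-2-enoate | C/C=C(\C)C(=O)OC/C(C[C@@H]1OC(=O)C(CBr)=C1)=C\CC[C@]1(C)O[C@@H]1C=O | intermediate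
23 | allylchromium(III) dichloride derived from 22 (CH2Br replaced by CH2CrCl2) | C/C=C(\C)C(=O)OC/C(C[C@@H]1OC(=O)C(C[Cr](Cl)Cl)=C1)=C\CC[C@]1(C)O[C@@H]1C=O | intermediate
24 | CNP0116446.1, (4S,5R,6S,7S,8S)-4,5-epoxy-6-hydroxy-14-tigloyloxygermacra-1(10),11(13)-dien-12,8-olide (cis-oxirane, C2/C9 trans across C1=C10) | C=C1C(=O)O[C@H]2C/C(COC(=O)/C(C)=C/C)=C/CC[C@]3(C)O[C@@H]3[C@@H](O)[C@H]12 | target

**Totals**
Total step count: 15. Longest linear sequence: 14 steps (1 to 24 through steps 1, 2 and 4–15).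

**Steps most likely to fail**

Step 15. The process at risk is addition to the wrong face of the C6 aldehyde during ring closure, with the Felkin sense of the epoxy aldehyde overriding the chair control and giving the C6 epimer; intermolecular allylation is countered by dilution. The fallback sets out from 22, which is cyclised as in step 15 to the 6R alcohol 6-epi-24 F1. A Mitsunobu reaction of F1 with formic acid (PPh3, DIAD, THF, 0 °C) inverts C6 and gives the 6S formate 6-O-formyl-24 F2. Selective methanolysis of the formate (KHCO3, MeOH, 0 °C), which the tiglate and the lactone should survive, comes back to the route at 24.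

Step 11. The process at risk is slow ring closure of the electron-poor 1,1-disubstituted bromomethyl acrylate, with catalyst decay and loss of the allylic bromide on prolonged heating. The fallback sets out from 16 and brings C13 in after the ring is made. Acylation with acryloyl chloride (iPr2NEt, CH2Cl2, −20 °C) gives the acrylate F3. RCM of this monosubstituted acrylate (Grubbs II, CH2Cl2, 40 °C) gives the unsubstituted butenolide F4. Morita–Baylis–Hillman hydroxymethylation at C11 (aq. formaldehyde, imidazole or PBu3 as catalyst, THF) gives the hydroxymethyl butenolide F5, and Appel bromination (CBr4, PPh3, CH2Cl2, 0 °C) comes back at 19.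

Step 6. The process at risk is ruthenium-hydride-mediated double-bond migration in the skipped diene and erosion of E/Z selectivity in the cross-metathesis, which would pass on to the C8 configuration. The fallback sets out from 11 and avoids metathesis and the transient oxirane. 9-BBN hydroboration of the terminal alkene with NaBO3 oxidation gives the primary alcohol F6, and Dess–Martin oxidation gives the aldehyde F7. D-Proline-catalysed α-aminoxylation with nitrosobenzene (CHCl3, 0 °C) sets C8 and gives the (S)-α-anilinooxy aldehyde F8. Lombardo methylenation (Zn, CH2Br2, TiCl4, THF) gives the allylic N-phenylhydroxylamine ether F9, and N–O cleavage (Zn, AcOH) comes back at 16, bypassing 13–15.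

**Further compounds**
F1 | step 15 | 6-epi-24, (4S,5R,6R,7S,8S)-isomer of the target | C=C1C(=O)O[C@H]2C/C(COC(=O)/C(C)=C/C)=C/CC[C@]3(C)O[C@@H]3[C@H](O)[C@H]12
F2 | step 15 | 6-O-formyl-24 (6S formate) | C=C1C(=O)O[C@H]2C/C(COC(=O)/C(C)=C/C)=C/CC[C@]3(C)O[C@@H]3[C@@H](OC=O)[C@H]12
F3 | step 11 | (2Z,6Z)-2-[(S)-2-(acryloyloxy)but-3-en-1-yl]-8-[(tert-butyldimethylsilyl)oxy]-6-methylocta-2,6-dien-1-yl (E)-2-methylbut-2-enoate | C/C=C(\C)C(=O)OC/C(C[C@H](OC(=O)C=C)C=C)=C\CC/C(C)=C\CO[Si](C)(C)C(C)(C)C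
F4 | step 11 | (2Z,6Z)-8-[(tert-butyldimethylsilyl)oxy]-6-methyl-2-{[(S)-5-oxo-2,5-dihydrofuran-2-yl]methyl}octa-2,6-dien-1-yl (E)-2-methylbut-2-enoate | C/C=C(\C)C(=O)OC/C(C[C@@H]1OC(=O)C=C1)=C\CC/C(C)=C\CO[Si](C)(C)C(C)(C)C
F5 | step 11 | (2Z,6Z)-8-[(tert-butyldimethylsilyl)oxy]-2-{[(S)-4-(hydroxymethyl)-5-oxo-2,5-dihydrofuran-2-yl]methyl}-6-methylocta-2,6-dien-1-yl (E)-2-methylbut-2-enoate | C/C=C(\C)C(=O)OC/C(C[C@@H]1OC(=O)C(CO)=C1)=C\CC/C(C)=C\CO[Si](C)(C)C(C)(C)C
F6 | step 6 | (2Z,6Z)-8-[(tert-butyldimethylsilyl)oxy]-2-(3-hydroxypropyl)-6-methylocta-2,6-dien-1-yl (E)-2-methylbut-2-enoate | C/C=C(\C)C(=O)OC/C(CCCO)=C\CC/C(C)=C\CO[Si](C)(C)C(C)(C)C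
F7 | step 6 | (2Z,6Z)-8-[(tert-butyldimethylsilyl)oxy]-6-methyl-2-(3-oxopropyl)octa-2,6-dien-1-yl (E)-2-methylbut-2-enoate | C/C=C(\C)C(=O)OC/C(CCC=O)=C\CC/C(C)=C\CO[Si](C)(C)C(C)(C)C
F8 | step 6 | (2Z,6Z)-8-[(tert-butyldimethylsilyl)oxy]-6-methyl-2-[(S)-3-oxo-2-(phenylaminooxy)propyl]octa-2,6-dien-1-yl (E)-2-methylbut-2-enoate | C/C=C(\C)C(=O)OC/C(C[C@H](ONc1ccccc1)C=O)=C\CC/C(C)=C\CO[Si](C)(C)C(C)(C)C
F9 | step 6 | (2Z,6Z)-8-[(tert-butyldimethylsilyl)oxy]-6-methyl-2-[(S)-2-(phenylaminooxy)but-3-en-1-yl]octa-2,6-dien-1-yl (E)-2-methylbut-2-enoate | C/C=C(\C)C(=O)OC/C(C[C@H](ONc1ccccc1)C=C)=C\CC/C(C)=C\CO[Si](C)(C)C(C)(C)C
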